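## Retrosynthetic overview

1. Open the chroman C2–O bond to reach an achiral quinone that is an isomer of the target. In the forward direction, one enantioselective palladium-catalysed cycloisomerisation closes the pyran ring, sets C2 (R) and creates the 1E alkene.
2. The quinone comes from the hydroquinone dimethyl ether by oxidative demethylation.
3. The (3E,6Z)-skipped diene is cut between the vinylic CH and the doubly allylic CH2, giving an (E)-alkenylalane (from an arylbutyne) and a (Z)-allylic chloride.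
4. The (Z)-allylic chloride comes from a propargylic alcohol, where directed syn-methylmagnesiation fixes Z, and that alcohol comes from dihydro-β-ionone. The arylbutyne comes from 2,5-dimethoxybenzyl chloride and silylpropyne.
5. Ring order: the cyclohexene ring and the arene are bought. The pyran ring is the only ring formed, in the last step.

Assumption: compounds 1, 9 and 10 are bought, and the BOXAX ligand (either antipode, made from phenylalaninol) is a catalyst component whose preparation is not counted.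

## Route

Step 1
Reactants: 1 dihydro-β-ionone [4-(2,6,6-trimethylcyclohex-1-en-1-yl)butan-2-one]
Product: 4 5-(2,6,6-trimethylcyclohex-1-en-1-yl)pent-2-yn-1-ol, via enol phosphate 2 (not isolated), via lithium acetylide 3 (not isolated)
Conditions: LiN(i-Pr)2 (1.05 equiv), THF, −78 °C; ClP(O)(OEt)2 (1.1 equiv), −78 → 23 °C; LiN(i-Pr)2 (2.3 equiv), −78 → 23 °C; (CH2O)n (4 equiv), −20 → 23 °C; aq NH4Cl
Reagents that add atoms: paraformaldehyde (reacts as formaldehyde), C=O
Why: Kinetic deprotonation at CH3, O-phosphorylation and double elimination (Negishi methyl-ketone-to-alkyne protocol) end at acetylide 3, which adds to formaldehyde in the same flask (acetylide hydroxymethylation); the tetrasubstituted ring alkene is inert and no stereocentre is made.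

Step 2
Reactants: 4 5-(2,6,6-trimethylcyclohex-1-en-1-yl)pent-2-yn-1-ol
Product: 6 (Z)-3-methyl-5-(2,6,6-trimethylcyclohex-1-en-1-yl)pent-2-en-1-ol, via alkenylmagnesium alkoxide 5 (not isolated)
Conditions: MeMgBr (5 equiv), Fe(acac)3 (20 mol %), THF, −78 → 0 °C, 8 h; aq NH4Cl
Reagents that add atoms: methylmagnesium bromide, C[Mg]Br
Why: Alkoxide-directed iron-catalysed syn-carbomagnesiation of a propargylic alcohol puts CH3 on the distal alkyne carbon and Mg next to CH2O, so protonolysis of 5 leaves CH3 cis to H and the ring-bearing chain cis to CH2OH, which is the Z-trisubstituted alkene of the target.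

Step 3
Reactants: 6 (Z)-3-methyl-5-(2,6,6-trimethylcyclohex-1-en-1-yl)pent-2-en-1-ol
Product: 8 2-[(3Z)-5-chloro-3-methylpent-3-en-1-yl]-1,3,3-trimethylcyclohex-1-ene, via allylic mesylate 7 (not isolated)
Conditions: MsCl (1.2 equiv), LiCl (3 equiv), 2,4,6-collidine (1.5 equiv), DMF, 0 °C, 2 h
Reagents that add atoms: lithium chloride, [Li+].[Cl-]
Why: Collington–Meyers chlorination, in which chloride displaces the primary allylic mesylate by SN2 at 0 °C; neryl-type alcohols react under these conditions without allylic transposition or Z/E leakage.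

Step 4
Reactants: 9 1-(trimethylsilyl)propyne; 10 2-(chloromethyl)-1,4-dimethoxybenzene
Product: 13 2-(but-3-yn-1-yl)-1,4-dimethoxybenzene, via lithiated silylpropyne 11 (not isolated), via silylated arylbutyne 12 (not isolated)
Conditions: 9, n-BuLi (1.05 equiv), THF, −78 → −20 °C; 10, −78 → 23 °C; then K2CO3 (0.3 equiv), MeOH, 23 °C, 3 h
Reagents that add atoms: none
Why: Propargylic lithiation of the C-silylated propyne and SN2 benzylation at its CH2 terminus (the silyl group blocks the alkyne C–H and disfavours allene formation), followed by methanolytic protodesilylation.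

Step 5
Reactants: 13 2-(but-3-yn-1-yl)-1,4-dimethoxybenzene; 8 2-[(3Z)-5-chloro-3-methylpent-3-en-1-yl]-1,3,3-trimethylcyclohex-1-ene
Product: 15 2-[(3E,6Z)-3,7-dimethyl-9-(2,6,6-trimethylcyclohex-1-en-1-yl)nona-3,6-dien-1-yl]-1,4-dimethoxybenzene, via alkenylalane 14 (not isolated)
Conditions: 13, Me3Al (2 equiv), Cp2ZrCl2 (25 mol %), ClCH2CH2Cl, 23 °C, 12 h; then 8 (0.9 equiv), Pd(PPh3)4 (5 mol %), THF, 23 °C, 6 h; cold dilute HCl
Reagents that add atoms: trimethylaluminium, C[Al](C)C
Why: Negishi zirconium-catalysed syn-methylalumination gives the (E)-alkenylalane, and the palladium-catalysed alkenyl–allyl cross-coupling joins it to the primary allyl terminus with retention of both alkene geometries, as established for neryl and geranyl chlorides.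

Step 6
Reactants: 15 2-[(3E,6Z)-3,7-dimethyl-9-(2,6,6-trimethylcyclohex-1-en-1-yl)nona-3,6-dien-1-yl]-1,4-dimethoxybenzene
Product: 16 2-[(3E,6Z)-3,7-dimethyl-9-(2,6,6-trimethylcyclohex-1-en-1-yl)nona-3,6-dien-1-yl]cyclohexa-2,5-diene-1,4-dione
Conditions: (NH4)2Ce(NO3)6 (2.3 equiv), MeCN/CH2Cl2/H2O, 0 °C, 20 min
Reagents that add atoms: water, O (ipso attack; both methoxy groups leave as methanol)
Why: Oxidative demethylation of a hydroquinone dimethyl ether by tetravalent cerium (two single-electron oxidations, ipso attack of water, loss of methanol) is much faster than oxidation of the isolated alkenes, as in polyprenylquinone syntheses.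

Step 7
Reactants: 16 2-[(3E,6Z)-3,7-dimethyl-9-(2,6,6-trimethylcyclohex-1-en-1-yl)nona-3,6-dien-1-yl]cyclohexa-2,5-diene-1,4-dione
Product: 18 (2R)-2-methyl-2-[(1E,3Z)-4-methyl-6-(2,6,6-trimethylcyclohex-1-en-1-yl)hexa-1,3-dien-1-yl]-3,4-dihydro-2H-chromen-6-ol, via hydroquinone 17 (not isolated)
Conditions: Pd2(dba)3·CHCl3 (5 mol %), (R,R)-Bn-BOXAX [(R)-2,2'-bis((4R)-4-benzyl-4,5-dihydrooxazol-2-yl)-1,1'-binaphthyl, 20 mol %], CF3CO2H (20 mol %, two per Pd), MeOH/CH2Cl2 3:1, 0.05 M, 25 °C, Ar, dark, 24–48 h; filter through silica at full conversion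
Reagents that add atoms: none
Why: Proposed new method: a redox-neutral, enantioselective quinone-to-chromanol cycloisomerisation in which the substrate's own quinone is the oxidant and then becomes the nucleophile. Zerovalent palladium carrying the BOXAX ligand binds η2 to the quinone of 16 and is protonated by CF3CO2H to divalent palladium plus hydroquinone 17 (the known acid-induced step of benzoquinone reoxidation). The ortho OH of 17 then adds 6-exo to the ligand-differentiated face of the 3E-trisubstituted alkene (oxypalladation), which forms the C2–O bond and sets C2. The only β-hydrogens are those of the doubly allylic CH2, so syn β-hydride elimination gives the 1E alkene conjugated with the untouched Z alkene, and HPd(OCOCF3) collapses to zerovalent palladium, which the next molecule of 16 captures. The step is therefore a pure isomerisation (C26H36O2 to C26H36O2) with no external oxidant that could attack the chromanol. The closest known reaction type is the enantioselective Wacker-type cyclisation of 2-(alk-3-enyl)phenols to 2-methyl-2-vinylchromans with Pd(OCOCF3)2/BOXAX and external p-benzoquinone; by extrapolation from those cases the (R,R) ligand is expected to give 2R, the sense is checked on the first run, and the antipodal ligand is used if needed.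

## Compound list

1 | dihydro-β-ionone, 4-(2,6,6-trimethylcyclohex-1-en-1-yl)butan-2-one | CC1=C(CCC(C)=O)C(C)(C)CCC1 | starting material
2 | diethyl 4-(2,6,6-trimethylcyclohex-1-en-1-yl)but-1-en-2-yl phosphate | CC1=C(CCC(=C)OP(=O)(OCC)OCC)C(C)(C)CCC1 | intermediate (not isolated)
3 | [4-(2,6,6-trimethylcyclohex-1-en-1-yl)but-1-yn-1-yl]lithium | CC1=C(CCC#C[Li])C(C)(C)CCC1 | intermediate (not isolated)
4 | 5-(2,6,6-trimethylcyclohex-1-en-1-yl)pent-2-yn-1-ol | CC1=C(CCC#CCO)C(C)(C)CCC1 | intermediate
5 | bromomagnesium alkoxide of the 2-(bromomagnesio)-3-methylpent-2-en-1-ol, Mg cis to the new CH3 | CC1=C(CC/C(C)=C(/[Mg]Br)CO[Mg]Br)C(C)(C)CCC1 | intermediate (not isolated)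
6 | (Z)-3-methyl-5-(2,6,6-trimethylcyclohex-1-en-1-yl)pent-2-en-1-ol | CC1=C(CC/C(C)=C\CO)C(C)(C)CCC1 | intermediate
7 | (Z)-3-methyl-5-(2,6,6-trimethylcyclohex-1-en-1-yl)pent-2-en-1-yl methanesulfonate | CC1=C(CC/C(C)=C\COS(C)(=O)=O)C(C)(C)CCC1 | intermediate (not isolated)
8 | 2-[(3Z)-5-chloro-3-methylpent-3-en-1-yl]-1,3,3-trimethylcyclohex-1-ene | CC1=C(CC/C(C)=C\CCl)C(C)(C)CCC1 | intermediate
9 | 1-(trimethylsilyl)propyne | CC#C[Si](C)(C)C | starting material
10 | 2-(chloromethyl)-1,4-dimethoxybenzene | COc1ccc(OC)c(CCl)c1 | starting material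
11 | [3-(trimethylsilyl)prop-2-yn-1-yl]lithium | [Li]CC#C[Si](C)(C)C | intermediate (not isolated)
12 | [4-(2,5-dimethoxyphenyl)but-1-yn-1-yl]trimethylsilane | COc1ccc(OC)c(CCC#C[Si](C)(C)C)c1 | intermediate (not isolated)
13 | 2-(but-3-yn-1-yl)-1,4-dimethoxybenzene | COc1ccc(OC)c(CCC#C)c1 | intermediate
14 | [(E)-4-(2,5-dimethoxyphenyl)-2-methylbut-1-en-1-yl]dimethylaluminium | COc1ccc(OC)c(CC/C(C)=C/[Al](C)C)c1 | intermediate (not isolated)
15 | 2-[(3E,6Z)-3,7-dimethyl-9-(2,6,6-trimethylcyclohex-1-en-1-yl)nona-3,6-dien-1-yl]-1,4-dimethoxybenzene | CC1=C(CC/C(C)=C\C/C=C(\C)CCc2cc(OC)ccc2OC)C(C)(C)CCC1 | intermediate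
16 | 2-[(3E,6Z)-3,7-dimethyl-9-(2,6,6-trimethylcyclohex-1-en-1-yl)nona-3,6-dien-1-yl]cyclohexa-2,5-diene-1,4-dione | CC1=C(CC/C(C)=C\C/C=C(\C)CCC2=CC(=O)C=CC2=O)C(C)(C)CCC1 | intermediate
17 | 2-[(3E,6Z)-3,7-dimethyl-9-(2,6,6-trimethylcyclohex-1-en-1-yl)nona-3,6-dien-1-yl]benzene-1,4-diol | CC1=C(CC/C(C)=C\C/C=C(\C)CCc2cc(O)ccc2O)C(C)(C)CCC1 | intermediate (not isolated)
18 | (2R)-2-methyl-2-[(1E,3Z)-4-methyl-6-(2,6,6-trimethylcyclohex-1-en-1-yl)hexa-1,3-dien-1-yl]-3,4-dihydro-2H-chromen-6-ol | CC1=C(CC/C(C)=C\C=C\[C@@]2(C)CCc3cc(O)ccc3O2)C(C)(C)CCC1 | target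

## Step count and risks

Total steps: 7.
Longest linear sequence: 6 (steps 1, 2, 3, 5, 6, 7).

**Step 7 (the proposed new step).**
- Risks:
  - There may be no turnover.
  - The ee may be low on a skipped diene.
  - Pd–H may isomerise the Z alkene.
  - Zerovalent palladium left at the end may ionise the tertiary dienyl aryl ether.
- The fallback uses known chemistry. It sets out from 13 and 8 and comes back at 18. The chroman is built first by the established palladium-catalysed asymmetric allylic etherification, and the chain is attached afterwards by olefination.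
- Alane 14, made from 13 as in step 5, is converted with n-BuLi into the lithium aluminate F1 and hydroxymethylated with paraformaldehyde to (E)-5-(2,5-dimethoxyphenyl)-3-methylpent-2-en-1-ol F2. ClCO2Me/pyridine gives the methyl carbonate F3. (NH4)2Ce(NO3)6 gives the quinone carbonate F4, and aqueous Na2S2O4 gives the hydroquinone carbonate F5.
- Pd2(dba)3·CHCl3, the DACH-phenyl Trost ligand (antipode chosen for 2R) and AcOH in CH2Cl2 cyclise it to (R)-2-methyl-2-vinylchroman-6-ol F6. TBSCl/imidazole gives the silyl ether F7. OsO4 (cat.)/NaIO4/2,6-lutidine leads through the diol F8 to (R)-6-(tert-butyldimethylsilyloxy)-2-methylchroman-2-carbaldehyde F9.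
- Chloride 8 with NaP(O)(OEt)2 in THF gives the (Z)-allylic phosphonate F10. Deprotonation with LiN(SiMe3)2 at −78 °C and Horner–Wadsworth–Emmons reaction with F9 gives the silyl ether of the target F11, and Bu4NF releases 18.

**Step 2.**
- Risks: incomplete carbomagnesiation, the wrong regioisomer, or reduced by-products.
- The fallback sets out from 1 and comes back at 6. It replaces the directed carbometalation by conjugate addition to an ynoate.
- The step 1 sequence is run as far as acetylide 3, which is quenched with ClCO2Me to give methyl 5-(2,6,6-trimethylcyclohex-1-en-1-yl)pent-2-ynoate F12. Me2CuLi in THF at −78 °C, with a cold MeOH quench, gives by syn addition methyl (Z)-3-methyl-5-(2,6,6-trimethylcyclohex-1-en-1-yl)pent-2-enoate F13. i-Bu2AlH in CH2Cl2 at −78 °C gives 6.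

**Step 5.**
- Risks: Me3Al may ionise 8, the π-allylpalladium intermediate may leak Z to E, or methyl may transfer instead of the alkenyl group.
- The fallback sets out from 13 and 8 and comes back at 15. It avoids both free Me3Al and any π-allyl intermediate.
- Alane 14 is quenched with I2 to give 2-[(E)-4-iodo-3-methylbut-3-en-1-yl]-1,4-dimethoxybenzene F14, which is purified. Iodine–magnesium exchange with i-PrMgCl·LiCl (THF, 0 → 23 °C, retention) gives the alkenylmagnesium chloride F15. Li2CuCl4 (5 mol %) in THF at −20 °C couples it with 8 by direct SN2 substitution at the primary carbon to give 15.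

## Further compounds

F1 | step 7 | lithium butyl[(E)-4-(2,5-dimethoxyphenyl)-2-methylbut-1-en-1-yl]dimethylaluminate | [Li+].CCCC[Al-](C)(C)/C=C(\C)CCc1cc(OC)ccc1OC
F2 | step 7 | (E)-5-(2,5-dimethoxyphenyl)-3-methylpent-2-en-1-ol | OC/C=C(\C)CCc1cc(OC)ccc1OC
F3 | step 7 | (E)-5-(2,5-dimethoxyphenyl)-3-methylpent-2-en-1-yl methyl carbonate | COC(=O)OC/C=C(\C)CCc1cc(OC)ccc1OC
F4 | step 7 | (E)-5-(3,6-dioxocyclohexa-1,4-dien-1-yl)-3-methylpent-2-en-1-yl methyl carbonate | COC(=O)OC/C=C(\C)CCC1=CC(=O)C=CC1=O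
F5 | step 7 | (E)-5-(2,5-dihydroxyphenyl)-3-methylpent-2-en-1-yl methyl carbonate | COC(=O)OC/C=C(\C)CCc1cc(O)ccc1O
F6 | step 7 | (R)-2-methyl-2-vinylchroman-6-ol | C=C[C@@]1(C)CCc2cc(O)ccc2O1
F7 | step 7 | (R)-6-(tert-butyldimethylsilyloxy)-2-methyl-2-vinylchroman | C=C[C@@]1(C)CCc2cc(O[Si](C)(C)C(C)(C)C)ccc2O1
F8 | step 7 | 1-[(R)-6-(tert-butyldimethylsilyloxy)-2-methylchroman-2-yl]ethane-1,2-diol (carbinol epimers) | OCC(O)[C@@]1(C)CCc2cc(O[Si](C)(C)C(C)(C)C)ccc2O1
F9 | step 7 | (R)-6-(tert-butyldimethylsilyloxy)-2-methylchroman-2-carbaldehyde | O=C[C@@]1(C)CCc2cc(O[Si](C)(C)C(C)(C)C)ccc2O1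
F10 | step 7 | diethyl [(Z)-3-methyl-5-(2,6,6-trimethylcyclohex-1-en-1-yl)pent-2-en-1-yl]phosphonate | CC1=C(CC/C(C)=C\CP(=O)(OCC)OCC)C(C)(C)CCC1
F11 | step 7 | tert-butyldimethylsilyl ether of 18 | CC1=C(CC/C(C)=C\C=C\[C@@]2(C)CCc3cc(O[Si](C)(C)C(C)(C)C)ccc3O2)C(C)(C)CCC1
F12 | step 2 | methyl 5-(2,6,6-trimethylcyclohex-1-en-1-yl)pent-2-ynoate | CC1=C(CCC#CC(=O)OC)C(C)(C)CCC1
F13 | step 2 | methyl (Z)-3-methyl-5-(2,6,6-trimethylcyclohex-1-en-1-yl)pent-2-enoate | CC1=C(CC/C(C)=C\C(=O)OC)C(C)(C)CCC1
F14 | step 5 | 2-[(E)-4-iodo-3-methylbut-3-en-1-yl]-1,4-dimethoxybenzene | COc1ccc(OC)c(CC/C(C)=C/I)c1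
F15 | step 5 | [(E)-4-(2,5-dimethoxyphenyl)-2-methylbut-1-en-1-yl]magnesium chloride | COc1ccc(OC)c(CC/C(C)=C/[Mg]Cl)c1
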